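(The numbers in the tables are calculated with constants of no real substance; the scatter is artificial.)

Monday's run, with 0.18 mM of protic impurity in 18 mM of starting material, is my one guide to a new flask charged with twice that impurity.

- Monday's: starting material 18 mM; protic impurity 0.18 mM; run made earlier
- flask: starting material 18 mM; protic impurity 0.360 mM; time 2.5 min

Monday's run (percent of the starting material charged)

| time / s | product / % | starting material / % |
|---|---|---|
| 10.0 | 66.0 | 27.4 |
| 12.0 | 69.9 | 25.0 |
| 20.0 | 77.8 | 17.1 |
| 25.0 | 81.3 | 14.6 |
| 40.0 | 86.4 | 9.9 |
| 50.0 | 88.3 | 8.4 |

(standard deviation of a reading: 0.3 percentage points)

- amount of product in percent of the starting material charged, at 8.0 s, 40 s and 2.5 min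

- percentages count the starting material that a species holds: one product counts as two
- the analysis behind the earlier runs scatters by 0.3 percentage points, standard deviation
- a reading or a percentage of product counts all its forms, free or not
- no earlier run changes the charge of protic impurity; that part of a forecast is a guess
- a reading of starting material is of its free form alone

In Monday's run the reciprocal of the free starting material, taken as a fraction of the charge, rises nearly straight with time. Between 25.0 s and 50.0 s it gains 0.202 s⁻¹; I call this slope of the second-order plot the climb. I assume that the doubled impurity leaves the climb alone, a guess that no run tests, and continuing from 50.0 s to 2.5 min gives 3.11% free starting material in the new flask.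

So on that guess product in the new flask stands at most at 96.9%. But Monday's two readings fall short of the whole charge, by 6.60% at 10.0 s and by 3.30% at 50.0 s, which is less. If each extra impurity costs one starting material, the extra charge takes 1.00%, and keeping Monday's last gap whole gives a floor of 92.6%. In Monday's run the gap shrinks with the starting material, and a straight line through its two ends gives 2.38% at 3.11% free starting material. This tightens the bracket to 93.5% through 94.5%, the lower end charging the extra impurity and the upper end not. The same shading of Monday's product gives 85.4% through 86.4% at 40 s, and extending its first two readings back gives 61.1% through 62.1% at 8.0 s.

The forecast says 60%, 85.5% and 93.5%, the first below my bracket, the second inside it and the last at its lower edge, and of the doubled impurity it says “It probably costs about one extra percent of starting material”.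

The new flask gives 61.1%, 85.6% and 93.9%.

    starting material + product ⇌ idle adduct, settled at all times (K = 37.0 L mol⁻¹)
    2 starting material → product (k = 7.00 L mol⁻¹ s⁻¹)
    starting material + protic impurity → quenched substrate (k = 27.0 L mol⁻¹ s⁻¹)

At 2.50 min the new flask holds 2.00% quenched substrate and 2.86% idle adduct, with 0.0631% of the impurity's own charge left and 3.11% free starting material. Carried on to 25.0 min, the climb gives 0.328% free starting material, and the new flask then holds 0.344%.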